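Ring A is disconnected at C1–C2 and C3–C4, so that C2–C3 is delivered as one two-carbon reagent. The structure invites this: C1 is a methylene on the quaternary C10 (a non-enolisable aldehyde in the precursor), C4 carries C19 at the ester level (a nucleophilic α-carbon), and between them ring A holds only the CH(OH)–CH2 unit C2–C3. In one operation the extended ester enolate of a monocyclic ring B aldehyde adds through C4 to vinyltriphenylphosphonium bromide and the ylide formed closes ring A by intramolecular Wittig reaction at C1. The C1=C2 and C5=C6 alkenes left behind are later hydroborated to the 2α-hydroxyl and to 5α-H/6α-OH.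

Key step: step 11

Convention: labdane numbering is used for every intermediate; α and β refer to the usual labdane drawing, in which the C20 methyl on C10 is β.

Assumption: in step 2 hydride is taken to enter anti to the bulkier dimethoxymethyl group; if the intrinsic preference were the opposite, the antipodal catalyst would give the same C10 configuration, and the carbinol centre is erased in step 8.

Step 1
Reactants: 1 2-methylcyclohexane-1,3-dione
Product: 3 2-(dimethoxymethyl)-2-methylcyclohexane-1,3-dione, via silyl enol ether 2 (not isolated)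
Conditions: TMSOTf (1.2 equiv), iPr2NEt, CH2Cl2, 0 °C; then HC(OMe)3, −78 → 0 °C
Reagents that add atoms: trimethyl orthoformate COC(OC)OC
Why: In situ silyl enol ether formation followed by TMSOTf-promoted Mukaiyama-type C-alkylation with the dimethoxycarbenium ion should place the masked C1 aldehyde carbon on C10, the silyl enol ether reacting at carbon.

Step 2
Reactants: 3 2-(dimethoxymethyl)-2-methylcyclohexane-1,3-dione
Product: 4 (2R,3S)-2-(dimethoxymethyl)-3-hydroxy-2-methylcyclohexan-1-one
Conditions: (R)-2-methyl-CBS-oxazaborolidine (10 mol%), BH3·SMe2, THF, −30 °C; then MeOH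
Reagents that add atoms: none
Why: Corey–Bakshi–Shibata reduction should desymmetrise the prochiral dione, the catalyst fixing the (S)-carbinol and the anti approach to the dimethoxymethyl group selecting one of the two enantiotopic carbonyls, which sets the quaternary centre C10.

Step 3
Reactants: 4 (2R,3S)-2-(dimethoxymethyl)-3-hydroxy-2-methylcyclohexan-1-one
Product: 5 (2R,3S)-3-(tert-butyldimethylsilyloxy)-2-(dimethoxymethyl)-2-methylcyclohexan-1-one
Conditions: TBSCl, imidazole, DMF, 40 °C
Reagents that add atoms: tert-butyldimethylsilyl chloride CC(C)(C)[Si](C)(C)Cl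
Why: Silylation protects the carbinol (the future C5 carbonyl) against the enolate and triflation chemistry of the next steps.

Step 4
Reactants: 5 (2R,3S)-3-(tert-butyldimethylsilyloxy)-2-(dimethoxymethyl)-2-methylcyclohexan-1-one
Product: 7 (2R,3S)-3-(tert-butyldimethylsilyloxy)-2-(dimethoxymethyl)-2,6-dimethylcyclohexan-1-one (both C8 epimers), via lithium enolate 6 (not isolated)
Conditions: LiN(iPr)2 (1.05 equiv), THF, −78 °C; MeI, −78 → −30 °C
Reagents that add atoms: iodomethane CI
Why: The ketone can enolise only toward C8 because C10 is quaternary, so enolate alkylation should install the C8 methyl (C17); the new centre is uncontrolled and is erased in step 5.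

Step 5
Reactants: 7 (2R,3S)-3-(tert-butyldimethylsilyloxy)-2-(dimethoxymethyl)-2,6-dimethylcyclohexan-1-one
Product: 9 enol triflate of 7 (C9–OTf on the C8=C9 alkene; C10 and C5 as in 5), via potassium enolate 8 (not isolated)
Conditions: KN(SiMe3)2, THF, −78 °C; PhNTf2, −78 → 0 °C
Reagents that add atoms: N-phenylbis(trifluoromethanesulfonimide) O=S(=O)(N(c1ccccc1)S(=O)(=O)C(F)(F)F)C(F)(F)F
Why: O-Triflation of the only possible (tetrasubstituted) enolate should fix the C8=C9 alkene regiospecifically.

Step 6
Reactants: 9 enol triflate of 7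
Product: 10 C9-vinyl diene silyl ether (C8=C9–C11=C12; C10 and C5 as in 5)
Conditions: Bu3SnCH=CH2, Pd(PPh3)4 (5 mol%), LiCl, THF, 65 °C
Reagents that add atoms: tributyl(vinyl)stannane C=C[Sn](CCCC)(CCCC)CCCC
Why: Stille coupling of the enol triflate should attach C11–C12 as a vinyl group, the later anchor for the butenolide.

Step 7
Reactants: 10 C9-vinyl diene silyl ether
Product: 11 2-(dimethoxymethyl)-2,4-dimethyl-3-vinylcyclohex-3-en-1-ol (C10 and C5 as in 4)
Conditions: Bu4NF, THF, rt
Reagents that add atoms: none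
Why: Fluoride should cleave the silyl ether while acetal and diene stay untouched.

Step 8
Reactants: 11 2-(dimethoxymethyl)-2,4-dimethyl-3-vinylcyclohex-3-en-1-ol
Product: 12 (S)-2-(dimethoxymethyl)-2,4-dimethyl-3-vinylcyclohex-3-en-1-one
Conditions: Dess–Martin periodinane, pyridine, CH2Cl2, rt
Reagents that add atoms: none
Why: Dess–Martin oxidation should give the C5 ketone; the auxiliary carbinol centre disappears and the quaternary C10 cannot epimerise.

Step 9
Reactants: 12 (S)-2-(dimethoxymethyl)-2,4-dimethyl-3-vinylcyclohex-3-en-1-one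
Product: 13 1-(ethoxyethynyl)-2-(dimethoxymethyl)-2,4-dimethyl-3-vinylcyclohex-3-en-1-ol (both C5 epimers; C10 as in 12)
Conditions: HC≡COEt, n-BuLi, THF, −78 °C; then 12, −78 → 0 °C; H2O
Reagents that add atoms: ethoxyacetylene C#COCC
Why: The slim lithium ethoxyacetylide should add to the hindered C5 ketone and bring in C4 and C19; the carbinol configuration is of no consequence.

Step 10
Reactants: 13 1-(ethoxyethynyl)-2-(dimethoxymethyl)-2,4-dimethyl-3-vinylcyclohex-3-en-1-ol
Product: 15 ethyl 2-(2-formyl-2,4-dimethyl-3-vinylcyclohex-3-en-1-ylidene)acetate (E/Z; C10 as in 12), via acetal enoate 14 (not isolated)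
Conditions: Sc(OTf)3 (5 mol%), EtOH, CH2Cl2, rt; then 1 M HCl, THF, rt
Reagents that add atoms: water O
Why: Meyer–Schuster rearrangement of the ethoxyalkynyl carbinol should give the α,β-unsaturated ethyl ester, and aqueous acid should then unmask the C1 aldehyde.

Step 11
Reactants: 15 ethyl 2-(2-formyl-2,4-dimethyl-3-vinylcyclohex-3-en-1-ylidene)acetate
Product: 18 ethyl 13,14,15,16,18-pentanorlabda-1,5,8,11-tetraen-19-oate (both C4 epimers), via lithium dienolate 16 (not isolated), via phosphorus ylide 17 (not isolated)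
Conditions: lithium 2,2,6,6-tetramethylpiperidide (1.05 equiv), THF, −78 °C; then CH2=CHPPh3Br (1.3 equiv), −78 → 65 °C
Reagents that add atoms: vinyltriphenylphosphonium bromide C=C[P+](c1ccccc1)(c1ccccc1)c1ccccc1.[Br-]
Why: The amide base removes a C6–H of 15 to give the extended ester dienolate 16, which adds through its α-carbon C4 to the β-carbon of the vinylphosphonium salt (new C3–C4 bond, C5=C6 left deconjugated) and so generates ylide 17, whose ylide carbon C2 attacks the C1 aldehyde in an intramolecular Wittig reaction (new C1–C2 bond, Ph3P=O lost). The closest known reaction type is the Schweizer annulation (Michael-initiated intramolecular Wittig olefination with vinyltriphenylphosphonium bromide), run here with a preformed lithium enolate. Ring A is closed in the Wittig event by 6-exo addition of the ylide carbon to the carbonyl through a bicyclic oxaphosphetane, which can only collapse to the endocyclic cis C1=C2 alkene. C4 becomes a stereocentre without control (both epimers are carried on because the centre is re-formed in step 12), and C10 is untouched. The step needs α- rather than γ-attack of the dienolate and no attack of base or enolate on the aldehyde: lithium ester dienolates react at the α-carbon under kinetic control, the aldehyde is non-enolisable and sits on quaternary C10, the base is non-nucleophilic and cannot deliver hydride, and only the conjugate addition/Wittig sequence is irreversible.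

Step 12
Reactants: 18 ethyl 13,14,15,16,18-pentanorlabda-1,5,8,11-tetraen-19-oate
Product: 20 ethyl 13,14,15,16-tetranorlabda-1,5,8,11-tetraen-19-oate (4α-methyl and 4β-ester), via lithium dienolate 19 (not isolated)
Conditions: LiN(iPr)2, THF/DMPU, −78 °C; MeI, −78 → −20 °C
Reagents that add atoms: iodomethane CI
Why: α-Alkylation of the extended ester enolate should create the quaternary C4, methyl iodide approaching the exocyclic enolate from the α-face, anti to the pseudo-axial C20 methyl that stands 1,3 to C4, so that C18 becomes α and the C19 ester β.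

Step 13
Reactants: 20 ethyl 13,14,15,16-tetranorlabda-1,5,8,11-tetraen-19-oate
Product: 21 13,14,15,16-tetranorlabda-1,5,8,11-tetraen-19-ol
Conditions: LiAlH4, Et2O, 0 °C; aqueous work-up
Reagents that add atoms: none
Why: Hydride reduction should convert the ester into the C19 hydroxymethyl group before the hydride-sensitive butenolide is introduced; the unconjugated and diene alkenes are inert.

Step 14
Reactants: 21 13,14,15,16-tetranorlabda-1,5,8,11-tetraen-19-ol; 22 4-bromofuran-2(5H)-one
Product: 25 2α,19-dihydroxylabda-5,8,13-trien-15,16-olide, via tris-9-BBN adduct 23 (not isolated), via C2-boryl butenolide 24 (not isolated)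
Conditions: 9-BBN (3.5 equiv), THF, 0 → 65 °C; then 22, PdCl2(dppf) (5 mol%), AsPh3, Cs2CO3, DMF/H2O, rt; then NaBO3·4H2O, rt
Reagents that add atoms: sodium perborate [Na+].[O-]OB=O
Why: 9-BBN should add to the terminal vinyl group (boron on C12) and, from the α-face anti to the C20 methyl, to C1=C2 with boron on C2 away from quaternary C10; only the primary B-alkyl group undergoes Suzuki–Miyaura coupling with the bromobutenolide, and oxidation of the remaining C2–B bond with retention should give the 2α-alcohol.

Step 15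
Reactants: 25 2α,19-dihydroxylabda-5,8,13-trien-15,16-olide
Product: 27 2α,6α,19-trihydroxylabda-8,13-dien-15,16-olide (CNP0387838.1), via C6-borane 26 (not isolated)
Conditions: BH3·THF (5 equiv), THF, 0 °C → rt; then NaBO3·4H2O, H2O, rt
Reagents that add atoms: sodium perborate [Na+].[O-]OB=O
Why: Hydroboration of the trisubstituted C5=C6 alkene should place boron on C6 and hydrogen on C5 by syn addition from the α-face (the β-face is screened by the axial C20 methyl and the axial C19 CH2O group), so that oxidation with retention gives the trans-fused ring system with 5α-H and 6α-OH; the tetrasubstituted C8=C9 alkene stays.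

Compound list

1 | 2-methylcyclohexane-1,3-dione | CC1C(=O)CCCC1=O | starting material
2 | 2-methyl-3-(trimethylsilyloxy)cyclohex-2-en-1-one | CC1=C(O[Si](C)(C)C)CCCC1=O | intermediate
3 | 2-(dimethoxymethyl)-2-methylcyclohexane-1,3-dione | COC(OC)C1(C)C(=O)CCCC1=O | intermediate
4 | (2R,3S)-2-(dimethoxymethyl)-3-hydroxy-2-methylcyclohexan-1-one (hydroxyl cis to the acetal group) | C[C@@]1(C(OC)OC)C(=O)CCC[C@@H]1O | intermediate
5 | (2R,3S)-3-(tert-butyldimethylsilyloxy)-2-(dimethoxymethyl)-2-methylcyclohexan-1-one | C[C@@]1(C(OC)OC)C(=O)CCC[C@@H]1O[Si](C)(C)C(C)(C)C | intermediate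
6 | lithium enolate of 5 (enolised toward C8) | [Li+].C[C@@]1(C(OC)OC)C([O-])=CCC[C@@H]1O[Si](C)(C)C(C)(C)C | intermediate
7 | (2R,3S)-3-(tert-butyldimethylsilyloxy)-2-(dimethoxymethyl)-2,6-dimethylcyclohexan-1-one (both C8 epimers) | C[C@@]1(C(OC)OC)C(=O)C(C)CC[C@@H]1O[Si](C)(C)C(C)(C)C | intermediate
8 | potassium enolate of 7 | [K+].C[C@@]1(C(OC)OC)C([O-])=C(C)CC[C@@H]1O[Si](C)(C)C(C)(C)C | intermediate
9 | enol triflate of 7 (C9–OTf, C8=C9; C10 and C5 as in 5) | C[C@@]1(C(OC)OC)C(OS(=O)(=O)C(F)(F)F)=C(C)CC[C@@H]1O[Si](C)(C)C(C)(C)C | intermediate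
10 | C9-vinyl diene silyl ether (C8=C9–C11=C12; C10 and C5 as in 5) | C[C@@]1(C(OC)OC)C(C=C)=C(C)CC[C@@H]1O[Si](C)(C)C(C)(C)C | intermediate
11 | 2-(dimethoxymethyl)-2,4-dimethyl-3-vinylcyclohex-3-en-1-ol (C10 and C5 as in 4) | C[C@@]1(C(OC)OC)C(C=C)=C(C)CC[C@@H]1O | intermediate
12 | (S)-2-(dimethoxymethyl)-2,4-dimethyl-3-vinylcyclohex-3-en-1-one | C[C@@]1(C(OC)OC)C(C=C)=C(C)CCC1=O | intermediate
13 | 1-(ethoxyethynyl)-2-(dimethoxymethyl)-2,4-dimethyl-3-vinylcyclohex-3-en-1-ol (both C5 epimers; C10 as in 12) | C[C@@]1(C(OC)OC)C(C=C)=C(C)CCC1(O)C#COCC | intermediate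
14 | ethyl 2-[2-(dimethoxymethyl)-2,4-dimethyl-3-vinylcyclohex-3-en-1-ylidene]acetate (E/Z; C10 as in 12) | C[C@@]1(C(OC)OC)C(C=C)=C(C)CCC1=CC(=O)OCC | intermediate
15 | ethyl 2-(2-formyl-2,4-dimethyl-3-vinylcyclohex-3-en-1-ylidene)acetate (E/Z; C10 as in 12) | C[C@@]1(C=O)C(C=C)=C(C)CCC1=CC(=O)OCC | intermediate
16 | lithium dienolate of 15 (C5=C6 and C4=C19–OLi) | [Li+].C[C@@]1(C=O)C(C=C)=C(C)CC=C1C=C([O-])OCC | intermediate
17 | phosphorus ylide: C4 adduct of 16 to the vinylphosphonium salt (C2=PPh3; both C4 epimers) | C[C@@]1(C=O)C(C=C)=C(C)CC=C1C(CC=P(c1ccccc1)(c1ccccc1)c1ccccc1)C(=O)OCC | intermediate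
18 | ethyl 13,14,15,16,18-pentanorlabda-1,5,8,11-tetraen-19-oate (10β-methyl; both C4 epimers) | CC1=C(C=C)[C@@]2(C)C=CCC(C(=O)OCC)C2=CC1 | intermediate
19 | lithium dienolate of 18 (C4=C19–OLi) | [Li+].CC1=C(C=C)[C@@]2(C)C=CCC(=C([O-])OCC)C2=CC1 | intermediate
20 | ethyl 13,14,15,16-tetranorlabda-1,5,8,11-tetraen-19-oate (4α-methyl, 4β-ester, 10β-methyl) | CC1=C(C=C)[C@@]2(C)C=CC[C@](C)(C(=O)OCC)C2=CC1 | intermediate
21 | 13,14,15,16-tetranorlabda-1,5,8,11-tetraen-19-ol | CC1=C(C=C)[C@@]2(C)C=CC[C@](C)(CO)C2=CC1 | intermediate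
22 | 4-bromofuran-2(5H)-one | BrC1=CC(=O)OC1 | starting material
23 | tris-9-BBN adduct of 21 (boron on C12, on C2α and on O19) | CC1=C(CCB3C4CCCC3CCC4)[C@@]2(C)C[C@@H](B3C4CCCC3CCC4)C[C@](C)(COB3C4CCCC3CCC4)C2=CC1 | intermediate
24 | Suzuki product still carrying the 2α-(9-BBN) group (19-O–B bond hydrolysed) | CC1=C(CCC3=CC(=O)OC3)[C@@]2(C)C[C@@H](B3C4CCCC3CCC4)C[C@](C)(CO)C2=CC1 | intermediate
25 | 2α,19-dihydroxylabda-5,8,13-trien-15,16-olide | CC1=C(CCC2=CC(=O)OC2)[C@@]2(C)C[C@@H](O)C[C@](C)(CO)C2=CC1 | intermediate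
26 | 6α-borane of 25 with 5α-H (drawn as RBH2, hydroxyls shown free) | CC1=C(CCC2=CC(=O)OC2)[C@@]2(C)C[C@@H](O)C[C@](C)(CO)[C@@H]2[C@@H](B)C1 | intermediate
27 | 2α,6α,19-trihydroxylabda-8,13-dien-15,16-olide (CNP0387838.1) | CC1=C(CCC2=CC(=O)OC2)[C@@]2(C)C[C@@H](O)C[C@](C)(CO)[C@@H]2[C@@H](O)C1 | target

Total step count: 15. Longest linear sequence: 15 steps (from 1; 22 is used as purchased).

Steps most likely to fail

Step 11. The amide base or the dienolate may add to the C1 aldehyde (aldol oligomerisation) before the conjugate addition, or the dienolate may react at C6 instead of C4. The fallback makes the C4 carbanion doubly stabilised, so that sodium hydride suffices in the presence of the aldehyde. It sets out from ketone 12: KN(SiMe3)2 and PhNTf2 should give the C5 enol triflate F1 (C5=C6), and coupling with sodium diethyl malonate under Pd(dba)2/P(tBu)3 should give the alkenylmalonate F2. Aqueous HCl should then free the aldehyde F3, and NaH with vinyltriphenylphosphonium bromide in THF/DMF should form the same two bonds and give the bicyclic geminal diester F4. Krapcho dealkoxycarbonylation (LiCl, wet DMSO, 150 °C) comes back to the route at ester 18.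

Step 15. Hydroboration of the hindered C5=C6 alkene is slow, so borane may reduce the butenolide in competition. The fallback finishes all hydroborations before the lactone is present. It sets out from alcohol 21: 9-BBN (65 °C), then BH3·THF, then NaBO3·4H2O should give the 2α,6α,12,19-tetraol F5. Appel iodination (I2, PPh3, imidazole, 0 °C) of the only unhindered primary hydroxyl should give the C12 iodide F6. Reductive cross-electrophile coupling of F6 with 22 (NiI2, 4,4′-di-tert-butyl-2,2′-bipyridine, Zn, DMA) comes back to the route at target 27.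

Step 12. The alkylation may show poor facial selectivity (attack syn to the C20 methyl) or occur at C6. The fallback replaces the ester by a nitrile, whose slim, linear anion is alkylated from the equatorial α-direction and leaves the nitrile axial. It sets out from ketone 12: Peterson olefination with Me3SiCH2CN/LiN(iPr)2 should give the unsaturated nitrile acetal F7, and aqueous HCl the aldehyde F8. The annulation of step 11 should give the bicyclic nitrile F9, and LiN(iPr)2/MeI the 4α-methyl-4β-nitrile F10. Reduction with iBu2AlH, hydrolysis and NaBH4 comes back to the route at alcohol 21.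

Further compounds

F1 | step 11 | C5 enol triflate of 12 (C5=C6; C10 as in 12) | C[C@@]1(C(OC)OC)C(C=C)=C(C)CC=C1OS(=O)(=O)C(F)(F)F
F2 | step 11 | diethyl 2-[6-(dimethoxymethyl)-4,6-dimethyl-5-vinylcyclohexa-1,4-dien-1-yl]malonate (C10 as in 12) | C[C@@]1(C(OC)OC)C(C=C)=C(C)CC=C1C(C(=O)OCC)C(=O)OCC
F3 | step 11 | diethyl 2-(6-formyl-4,6-dimethyl-5-vinylcyclohexa-1,4-dien-1-yl)malonate (C10 as in 12) | C[C@@]1(C=O)C(C=C)=C(C)CC=C1C(C(=O)OCC)C(=O)OCC
F4 | step 11 | bicyclic geminal diester: 4,4-bis(ethoxycarbonyl) analogue of 18 | CC1=C(C=C)[C@@]2(C)C=CCC(C(=O)OCC)(C(=O)OCC)C2=CC1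
F5 | step 15 | 13,14,15,16-tetranorlabd-8-ene-2α,6α,12,19-tetraol | CC1=C(CCO)[C@@]2(C)C[C@@H](O)C[C@](C)(CO)[C@@H]2[C@@H](O)C1
F6 | step 15 | 12-iodo-13,14,15,16-tetranorlabd-8-ene-2α,6α,19-triol | CC1=C(CCI)[C@@]2(C)C[C@@H](O)C[C@](C)(CO)[C@@H]2[C@@H](O)C1
F7 | step 12 | 2-[2-(dimethoxymethyl)-2,4-dimethyl-3-vinylcyclohex-3-en-1-ylidene]acetonitrile (E/Z; C10 as in 12) | C[C@@]1(C(OC)OC)C(C=C)=C(C)CCC1=CC#N
F8 | step 12 | 2-(2-formyl-2,4-dimethyl-3-vinylcyclohex-3-en-1-ylidene)acetonitrile (E/Z; C10 as in 12) | C[C@@]1(C=O)C(C=C)=C(C)CCC1=CC#N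
F9 | step 12 | 13,14,15,16,18-pentanorlabda-1,5,8,11-tetraene-19-nitrile (both C4 epimers) | CC1=C(C=C)[C@@]2(C)C=CCC(C#N)C2=CC1
F10 | step 12 | 13,14,15,16-tetranorlabda-1,5,8,11-tetraene-19-nitrile (4α-methyl, 4β-nitrile) | CC1=C(C=C)[C@@]2(C)C=CC[C@](C)(C#N)C2=CC1
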